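**Assumed target configuration:** reading the SMILES gives (2S) at C2 of both flavan units, so the target is the (2S,2'S) compound 24.

## The problem

Compound 24 is made of two (2S)-2-phenylchroman (flavan) units joined C8 to C8' through one methylene carbon. Unit A is a 7-hydroxy-5-methoxyflavan and unit B is its 6-methyl analogue.

Each benzo ring is a phloroglucinol whose three oxygens all differ: a methyl ether at C5, a free phenol at C7 and the pyran oxygen O1 on C8a. In unit B every ring position is substituted, so the oxygen pattern, the methyl group and the bridge must be placed without regiochemical doubt.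

The only stereocentres are the two C2 carbons. They lie eight bonds apart across the bridge, so neither can direct the other. Because the units differ in constitution, the mismatched combination is a diastereomer rather than an enantiomer, and both centres must be set by a reagent, preferably in one operation.

The fragile elements are:
- the methylene bridge between two very electron-rich rings (ipso protonation with retro-Friedel–Crafts cleavage in acid, and oxidation);
- the benzylic C2–O1 ether bonds (ionisation, hydrogenolysis);
- the free phenols.

The feature that allows a short assembly is that C4 of each pyran ring is a single carbon between the arene carbon C4a and the C3–C2(phenyl) pair. At the flavone oxidation level C4 is a carbonyl carbon that can come from carbon monoxide, C3–C2–Ph is phenylacetylene, and O1 is a phenol ortho to C4a.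

In the unfunctionalised diarylmethane the only ring carbons still bearing hydrogen are those that become C4a (two equivalent ones on ring A, one on ring B). The halogen needed at C4a can therefore be introduced without directing or protecting groups.

## Retrosynthesis

**Endgame, 24 back to 20.** Removing the two benzyl groups leads to 23, and restoring the C4 oxygens leads to the bis-flavan-4-ol 22 and the bis-flavanone 21. Taking out the hydrogens at C2 and C3 of both units then gives the bis-flavone dibenzyl ether 20. This removes both stereocentres at once. Compound 20 is flat and achiral, and a single catalytic enantioface-selective hydrogenation can address both C2=C3 bonds, so no enantioenriched fragment has to be carried through the construction. The forward sequence must hydrogenate both alkenes with the same facial sense, take C4 from carbonyl to methylene without ionising or cleaving C2–O1, and finally free the C7 phenols. The benzyl ethers are cut back to the bis-flavone diol 19; they are there because free 7-hydroxyflavones are acidic and poorly soluble in the hydrocarbon medium of the hydrogenation.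

**Key disconnection, 19 back to 14, 15 and 16.** In each unit the bonds C4a–C4, C4–C3 and O1–C2 are cut. This gives the bis(2-iodophenol) 14, two molecules of phenylacetylene 15 and two of carbon monoxide 16. The neighbouring cuts are weaker:
- a chalcone or 1,3-diketone route (cuts at O1–C2 and C2–C3 or C3–C4) needs an aryl methyl ketone on each ring and protection of the other phenols;
- a cut at O1–C8a needs a leaving group on a carbon that already bears oxygen.

The carbonylative cut needs only an iodide at C4a and a free phenol at C8a. Precursor 14 has no heterocycle and no stereocentre. The forward reaction must carbonylate both sites before alkyne coupling and close both rings in the 6-endo sense.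

**Iodide, 14 back to 13.** The two C–I bonds are cut to give the tetraphenol 13. No alternative site exists, since the only free ring carbons of 13 are the future C4a positions. The forward reaction must stop at one iodine per ring.

**Bridge, 13 back to 10 and 8.** The bond between the bridge carbon and ring A is cut, with the bridge carbon arriving as the formyl carbon of aldehyde 8 and ring A as aryllithium 11 generated from the bis-MOM ether 10. The intermediate is the diarylcarbinol 12. The alternative, an acid-catalysed union of a phenol with a hydroxybenzyl cation, would attack 5-methoxyresorcinol 9 at C4 as well as C2. Lithiation between the two acetal ethers gives one regioisomer only. The forward sequence needs one reductive acid step that removes the carbinol oxygen and all four MOM groups.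

**Ring B, 8 back to 1.** The formyl group of 8 is cut to give arene 6 (through aryllithium 7). The methyl ether is cut to give cresol 5, and the ring methyl is traced to the formyl group of 2 and so to 2,4,6-trihydroxybenzaldehyde 1. The formyl carbon of 1 thus becomes the C6 methyl of unit B. Its hydrogen bond to one ortho hydroxyl distinguishes the three phenols: the two that react become MOM ethers (later O1 and the C7 phenol) and the one held back becomes the C5 methyl ether. This avoids C-methylation of a phloroglucinol, which gives mixtures.

**Ring A, 10 back to 9.** Two O–MOM bonds are cut to give commercial 5-methoxyresorcinol 9, which already carries the C5 methyl ether.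

## Roads not taken

**Alternative 1:** Aryne cyclisation with aldehyde trapping.
- Cut: O1–C8a of unit B and the bond from C8 of unit B to the bridge carbon.
- Forward step: the bromoarene alcohol A2, which carries the (S)-carbinol on a three-carbon tether, is treated with lithium 2,2,6,6-tetramethylpiperidide. Deprotonation between bromine and the MOM ether and loss of bromide give the C8–C8a aryne. The tethered alkoxide adds to C8a and closes the pyran ring. The resulting C8 aryllithium adds to the flavan-8-carbaldehyde A3 to give the diarylcarbinol A1, which is then deoxygenated and deprotected.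
- Merits: each stereocentre is set in its own fragment by asymmetric reduction of a simple aryl ketone, so configurational purity can be secured and checked before the fragments meet. The tether fixes the regiochemistry of the aryne addition, and the ring and the bridge form in one operation.
- Weak points: two enantioenriched fragments are needed, each several steps long. A3 needs its own pyran ring made by another method, so the key step builds only one of the two heterocycles. The aryllithium is flanked by two oxygen substituents and must add to a 2,6-disubstituted aldehyde. The aryne can also be intercepted by the amine. A1 still needs the same acid and silane deoxygenation as 12.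
- Comparison: this road is better in stereochemical security. The chosen plan sets against that one operation that closes both rings from achiral components, no separate route per unit, and roughly half the step count.

**Alternative 2:** Double gold-catalysed hydroarylation.
- Cut: C4a–C4 in both units.
- Forward step: the bis[(S)-1-phenylprop-2-ynyl] aryl ether A4 is treated with (Ph3P)AuNTf2. Each electron-rich arene attacks the activated alkyne terminus 6-endo to give the bis-2H-chromene A5. One hydrogenation then saturates both C3=C4 bonds and removes the benzyl ethers to give 24.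
- Merits: no C4 oxygen is ever introduced, so the endgame is one step. The stereocentres come from an enantioenriched propargylic alcohol rather than from a late asymmetric catalysis. Conditions are mild and no pressurised carbon monoxide is needed.
- Weak points: the stereogenic C2–O bond of A4 is both benzylic and propargylic and carries an electron-rich aryloxy leaving group. A cationic gold catalyst can ionise it, leading to racemisation or propargyl Claisen rearrangement. Making A4 means etherifying di-ortho-substituted phenols with a secondary benzylic electrophile with clean inversion. Only the phenols that become O1 may be etherified, so the C7 phenols must be benzylated selectively first. On ring A this is a statistical monoprotection, and on ring B it means telling apart two hydroxyls that both flank the bridge. The 2H-chromene A5 can open electrocyclically to an ortho-quinone methide, which puts C2 at risk.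
- Comparison: after ring closure this road is shorter and more atom-economical. The chosen plan sets against that the absence of any phenol differentiation (only the hydroxyl ortho to the acyl group can cyclise) and the creation of the stereocentres on a configurationally stable saturated ring.

**Alternative 3:** Double iridium-catalysed allylic etherification.
- Cut: O1–C2 in both units.
- Forward step: the bis(2-vinylphenol) A6 and two molecules of cinnamyl methyl carbonate A7 react under [Ir(cod)Cl]2 and a chiral phosphoramidite to give the branched bis[(S)-1-phenylallyl] ether A8 with both stereocentres set. Double ring-closing metathesis with the second-generation Grubbs catalyst would give A5, and hydrogenation would finish as in Alternative 2.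
- Merits: like the chosen plan, both centres are set by one catalyst in one step. The sense of induction follows an established model, which the chosen hydrogenation cannot claim without a check. No C4 oxygen has to be removed.
- Weak points: each phenoxide is flanked by a vinyl group and the bridging benzyl group, and hindered phenoxides are poor partners in this etherification. A6 would be made from an iodide of the same kind as 14 by vinylation, and it additionally needs the selective benzylation described for A4. Electron-rich 2-vinylphenols oligomerise readily. The route again passes through A5, with its ring-opening liability.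
- Comparison: counted from the iodide, this road is about as long as the chosen one, and it is better in the predictability of the stereochemical outcome. The chosen plan sets against that a free tetraphenol as substrate, six skeletal bonds formed in the ring-forming step, and stereocentres that are never part of a 2H-chromene.

Key step: step 9

Assumption: the (R,R) enantiomer of 1,3-bis[1-(naphthalen-1-yl)ethyl]-4,5-dihydroimidazolium tetrafluoroborate is taken to deliver the (2S) configuration at both units; if a model flavone shows the opposite sense, the (S,S) salt is used instead.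

## Route

Step 1
Reactants: 1 2,4,6-trihydroxybenzaldehyde
Product: 2 2-hydroxy-4,6-bis(methoxymethoxy)benzaldehyde
Conditions: MOMCl (2.1 equiv), i-Pr2NEt, CH2Cl2, 0 °C to rt
Reagents that add atoms: chloromethyl methyl ether (MOMCl), COCCl
Why: O-alkylation of phenols to MOM ethers; the para hydroxyl and one ortho hydroxyl react, while the second ortho hydroxyl is held in a hydrogen bond to the formyl oxygen, is the least nucleophilic and stays free.

Step 2
Reactants: 2 2-hydroxy-4,6-bis(methoxymethoxy)benzaldehyde
Product: 5 3,5-bis(methoxymethoxy)-2-methylphenol, via aryl ethyl carbonate 3 (not isolated), via ortho-quinone methide 4 (not isolated)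
Conditions: ClCO2Et, Et3N, THF, 0 °C; then NaBH4, H2O, 0 °C to rt
Reagents that add atoms: none
Why: Reductive deoxygenation of a salicylaldehyde through its carbonate: hydride reduces the formyl group, the ethoxycarbonyl group moves to the benzylic oxygen and is expelled to give quinone methide 4, and a second hydride adds to its methylene carbon. The MOM ethers are inert to these basic conditions.

Step 3
Reactants: 5 3,5-bis(methoxymethoxy)-2-methylphenol
Product: 6 1-methoxy-3,5-bis(methoxymethoxy)-2-methylbenzene
Conditions: MeI, K2CO3, acetone, reflux
Reagents that add atoms: iodomethane, CI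
Why: Williamson ether synthesis on the only free phenol; this oxygen becomes the C5 methyl ether of unit B.

Step 4
Reactants: 6 1-methoxy-3,5-bis(methoxymethoxy)-2-methylbenzene
Product: 8 4-methoxy-2,6-bis(methoxymethoxy)-3-methylbenzaldehyde, via aryllithium 7 (not isolated)
Conditions: n-BuLi, TMEDA, THF, 0 °C; DMF, 0 °C to rt; aq NH4Cl
Reagents that add atoms: N,N-dimethylformamide, CN(C)C=O
Why: Directed ortho-metalation followed by formylation; the proton between the two MOM ethers is the most acidic because both acetal oxygens hold lithium, so the formyl group (the future bridge carbon) enters between the future C7 and C8a oxygens.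

Step 5
Reactants: 9 5-methoxyresorcinol
Product: 10 1-methoxy-3,5-bis(methoxymethoxy)benzene
Conditions: MOMCl (2.5 equiv), i-Pr2NEt, CH2Cl2, 0 °C to rt
Reagents that add atoms: chloromethyl methyl ether (MOMCl), COCCl
Why: O-alkylation of both phenols to MOM ethers, which serve as protecting groups and as directing groups for the lithiation in step 6.

Step 6
Reactants: 10 1-methoxy-3,5-bis(methoxymethoxy)benzene, 8 4-methoxy-2,6-bis(methoxymethoxy)-3-methylbenzaldehyde
Product: 12 [4-methoxy-2,6-bis(methoxymethoxy)phenyl][4-methoxy-2,6-bis(methoxymethoxy)-3-methylphenyl]methanol, via aryllithium 11 (not isolated)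
Conditions: n-BuLi, THF, 0 °C; then 8, -78 °C to rt; aq NH4Cl
Reagents that add atoms: none
Why: Directed ortho-metalation between the two MOM ethers followed by 1,2-addition of the aryllithium to the aldehyde, which places the bridge carbon at the future C8 of unit A with no regioisomer. The carbinol centre forms racemic and is removed in step 7.

Step 7
Reactants: 12 [4-methoxy-2,6-bis(methoxymethoxy)phenyl][4-methoxy-2,6-bis(methoxymethoxy)-3-methylphenyl]methanol
Product: 13 2-[(2,6-dihydroxy-4-methoxyphenyl)methyl]-5-methoxy-4-methylbenzene-1,3-diol
Conditions: Et3SiH (excess), CF3CO2H, CH2Cl2, 0 °C to rt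
Reagents that add atoms: none
Why: Ionic hydrogenation of a doubly activated diarylcarbinol combined with acidolysis of the four MOM ethers. The diarylmethyl cation is stabilised by four ortho oxygens and is reduced by the silane, which also scavenges the methoxymethyl cations before they can alkylate the rings.

Step 8
Reactants: 13 2-[(2,6-dihydroxy-4-methoxyphenyl)methyl]-5-methoxy-4-methylbenzene-1,3-diol
Product: 14 2-[(2,6-dihydroxy-3-iodo-4-methoxyphenyl)methyl]-4-iodo-5-methoxy-6-methylbenzene-1,3-diol
Conditions: I2 (2.0 equiv), NaHCO3, THF/H2O, 0 °C
Reagents that add atoms: iodine, II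
Why: Electrophilic aromatic iodination of phenoxides; ring B has one free carbon and ring A two equivalent ones, all of them future C4a positions, and the first iodine on ring A slows entry of a second one.

Step 9
Reactants: 14 2-[(2,6-dihydroxy-3-iodo-4-methoxyphenyl)methyl]-4-iodo-5-methoxy-6-methylbenzene-1,3-diol, 15 phenylacetylene (2 equiv), 16 carbon monoxide (2 equiv)
Product: 19 7-hydroxy-8-[(7-hydroxy-5-methoxy-6-methyl-4-oxo-2-phenyl-4H-chromen-8-yl)methyl]-5-methoxy-2-phenyl-4H-chromen-4-one, via bis-ynone 17 (not isolated), via bis-enaminone 18 (not isolated)
Conditions: PdCl2(PPh3)2 (10 mol%), Et2NH, CO (20 atm), 120 °C, no copper salt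
Reagents that add atoms: none
Why: Zerovalent palladium, formed in the flask from PdCl2(PPh3)2, inserts into each C4a–I bond; carbon monoxide inserts to give an aroylpalladium species, and coupling with the amine-deprotonated alkyne followed by reductive elimination forms C4a–C4 and C4–C3, giving bis-ynone 17. Diethylamine adds to each ynone at the phenyl-bearing carbon to give bis-enaminone 18, and the C8a hydroxyl then displaces the amine at that carbon by addition–elimination, forming O1–C2. Each pyranone ring therefore closes in the 6-endo mode (6-endo-trig on the enaminone, formally 6-endo-dig on the ynone). The closest known reaction type is the palladium-catalysed carbonylative Sonogashira coupling and cyclisation of 2-iodophenols with terminal alkynes to flavones, used here at two sites of one molecule. No stereocentre is formed. Carbonylation must precede alkyne coupling, which the carbon monoxide pressure, the absence of copper and the crowding of the doubly ortho-substituted arylpalladium species favour. The 6-endo closure must win over 5-exo closure to an aurone, which the secondary amine secures by way of the enaminone. Site selectivity is built into 14: on each ring only the C8a hydroxyl is ortho to the new acyl group, the C7 hydroxyl is para to it and the other ortho position carries the methyl ether, so no phenol needs protection.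

Step 10
Reactants: 19 7-hydroxy-8-[(7-hydroxy-5-methoxy-6-methyl-4-oxo-2-phenyl-4H-chromen-8-yl)methyl]-5-methoxy-2-phenyl-4H-chromen-4-one
Product: 20 7-(benzyloxy)-8-{[7-(benzyloxy)-5-methoxy-6-methyl-4-oxo-2-phenyl-4H-chromen-8-yl]methyl}-5-methoxy-2-phenyl-4H-chromen-4-one
Conditions: BnBr, K2CO3, DMF, 50 °C
Reagents that add atoms: benzyl bromide, BrCc1ccccc1
Why: Williamson ether synthesis on the two acidic C7 phenols, the only free hydroxyls; the benzyl ethers remove the acidic protons and make the substrate soluble for the hydrogenation.

Step 11
Reactants: 20 7-(benzyloxy)-8-{[7-(benzyloxy)-5-methoxy-6-methyl-4-oxo-2-phenyl-4H-chromen-8-yl]methyl}-5-methoxy-2-phenyl-4H-chromen-4-one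
Product: 22 (2S)-7-(benzyloxy)-8-{[(2S)-7-(benzyloxy)-4-hydroxy-5-methoxy-6-methyl-2-phenylchroman-8-yl]methyl}-5-methoxy-2-phenylchroman-4-ol (mixture of C4 epimers), via bis-flavanone dibenzyl ether 21 (not isolated)
Conditions: Ru(cod)(2-methylallyl)2, (R,R)-imidazolinium tetrafluoroborate of the assumption, KOt-Bu, n-hexane/toluene, H2 (100 bar), 40 °C; then NaBH4, THF/MeOH, 0 °C
Reagents that add atoms: none
Why: Ruthenium–N-heterocyclic carbene catalysed asymmetric hydrogenation of the flavone C2=C3 bonds. Each C2 is set by catalyst control through enantioface selection on the flat pyranone, independently at the two units, so a wrong-face event at one site gives a separable diastereomer rather than the enantiomer. NaBH4 then converges the ketone and partly over-reduced material to the C4 alcohols (mainly 2,4-cis), whose configuration does not matter.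

Step 12
Reactants: 22 (2S)-7-(benzyloxy)-8-{[(2S)-7-(benzyloxy)-4-hydroxy-5-methoxy-6-methyl-2-phenylchroman-8-yl]methyl}-5-methoxy-2-phenylchroman-4-ol
Product: 23 (2S)-7-(benzyloxy)-8-{[(2S)-7-(benzyloxy)-5-methoxy-2-phenylchroman-8-yl]methyl}-5-methoxy-6-methyl-2-phenylchromane
Conditions: Et3SiH (excess), CF3CO2H, CH2Cl2, -20 to 0 °C
Reagents that add atoms: none
Why: Ionic hydrogenation of benzylic alcohols; ionisation occurs at C4, where the cation is stabilised by the C5, C7 and C8a oxygens, and not at C2, so the silane delivers hydride to C4 and the C2 centres are untouched.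

Step 13
Reactants: 23 (2S)-7-(benzyloxy)-8-{[(2S)-7-(benzyloxy)-5-methoxy-2-phenylchroman-8-yl]methyl}-5-methoxy-6-methyl-2-phenylchromane
Product: 24 (2S)-8-{[(2S)-7-hydroxy-5-methoxy-2-phenylchroman-8-yl]methyl}-5-methoxy-6-methyl-2-phenylchroman-7-ol
Conditions: H2 (1 atm), Pd/C, EtOAc/MeOH, rt
Reagents that add atoms: none
Why: Hydrogenolysis of benzyl aryl ethers; at ambient pressure and temperature the cyclic benzylic C2–O1 ether of a flavan is retained, as is usual in the debenzylation of flavan benzyl ethers.

## Compound list

1 | 2,4,6-trihydroxybenzaldehyde | O=Cc1c(O)cc(O)cc1O | starting material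
2 | 2-hydroxy-4,6-bis(methoxymethoxy)benzaldehyde | O=Cc1c(O)cc(OCOC)cc1OCOC | intermediate
3 | ethyl 2-formyl-3,5-bis(methoxymethoxy)phenyl carbonate (not isolated) | CCOC(=O)Oc1cc(OCOC)cc(OCOC)c1C=O | intermediate
4 | 3,5-bis(methoxymethoxy)-6-methylidenecyclohexa-2,4-dien-1-one, ortho-quinone methide (not isolated) | C=C1C(=O)C=C(OCOC)C=C1OCOC | intermediate
5 | 3,5-bis(methoxymethoxy)-2-methylphenol | Cc1c(O)cc(OCOC)cc1OCOC | intermediate
6 | 1-methoxy-3,5-bis(methoxymethoxy)-2-methylbenzene | COc1cc(OCOC)cc(OCOC)c1C | intermediate
7 | [4-methoxy-2,6-bis(methoxymethoxy)-3-methylphenyl]lithium (not isolated) | [Li]c1c(OCOC)cc(OC)c(C)c1OCOC | intermediate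
8 | 4-methoxy-2,6-bis(methoxymethoxy)-3-methylbenzaldehyde | O=Cc1c(OCOC)cc(OC)c(C)c1OCOC | intermediate
9 | 5-methoxyresorcinol | COc1cc(O)cc(O)c1 | starting material
10 | 1-methoxy-3,5-bis(methoxymethoxy)benzene | COc1cc(OCOC)cc(OCOC)c1 | intermediate
11 | [4-methoxy-2,6-bis(methoxymethoxy)phenyl]lithium (not isolated) | [Li]c1c(OCOC)cc(OC)cc1OCOC | intermediate
12 | [4-methoxy-2,6-bis(methoxymethoxy)phenyl][4-methoxy-2,6-bis(methoxymethoxy)-3-methylphenyl]methanol, racemic at the carbinol carbon | COCOc1cc(OC)cc(OCOC)c1C(O)c1c(OCOC)cc(OC)c(C)c1OCOC | intermediate
13 | 2-[(2,6-dihydroxy-4-methoxyphenyl)methyl]-5-methoxy-4-methylbenzene-1,3-diol | COc1cc(O)c(Cc2c(O)cc(OC)c(C)c2O)c(O)c1 | intermediate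
14 | 2-[(2,6-dihydroxy-3-iodo-4-methoxyphenyl)methyl]-4-iodo-5-methoxy-6-methylbenzene-1,3-diol | COc1cc(O)c(Cc2c(O)c(C)c(OC)c(I)c2O)c(O)c1I | intermediate
15 | phenylacetylene | C#Cc1ccccc1 | starting material
16 | carbon monoxide | [C-]#[O+] | starting material
17 | bis-ynone: 14 with each iodine replaced by a 3-phenylprop-2-ynoyl group (not isolated) | COc1cc(O)c(Cc2c(O)c(C)c(OC)c(C(=O)C#Cc3ccccc3)c2O)c(O)c1C(=O)C#Cc1ccccc1 | intermediate
18 | bis-enaminone: 14 with each iodine replaced by a 3-(diethylamino)-3-phenylprop-2-enoyl group (not isolated) | COc1cc(O)c(Cc2c(O)c(C)c(OC)c(C(=O)C=C(N(CC)CC)c3ccccc3)c2O)c(O)c1C(=O)C=C(N(CC)CC)c1ccccc1 | intermediate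
19 | 7-hydroxy-8-[(7-hydroxy-5-methoxy-6-methyl-4-oxo-2-phenyl-4H-chromen-8-yl)methyl]-5-methoxy-2-phenyl-4H-chromen-4-one | COc1cc(O)c(Cc2c(O)c(C)c(OC)c3c2OC(c2ccccc2)=CC3=O)c2c1C(=O)C=C(c1ccccc1)O2 | intermediate
20 | 7-(benzyloxy)-8-{[7-(benzyloxy)-5-methoxy-6-methyl-4-oxo-2-phenyl-4H-chromen-8-yl]methyl}-5-methoxy-2-phenyl-4H-chromen-4-one | COc1cc(OCc2ccccc2)c(Cc2c(OCc3ccccc3)c(C)c(OC)c3c2OC(c2ccccc2)=CC3=O)c2c1C(=O)C=C(c1ccccc1)O2 | intermediate
21 | (2S)-7-(benzyloxy)-8-{[(2S)-7-(benzyloxy)-5-methoxy-6-methyl-4-oxo-2-phenylchroman-8-yl]methyl}-5-methoxy-2-phenylchroman-4-one (not isolated) | COc1cc(OCc2ccccc2)c(Cc2c(OCc3ccccc3)c(C)c(OC)c3c2O[C@H](c2ccccc2)CC3=O)c2c1C(=O)C[C@@H](c1ccccc1)O2 | intermediate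
22 | (2S)-7-(benzyloxy)-8-{[(2S)-7-(benzyloxy)-4-hydroxy-5-methoxy-6-methyl-2-phenylchroman-8-yl]methyl}-5-methoxy-2-phenylchroman-4-ol, C4 and C4' as epimer mixtures (mainly 2,4-cis) | COc1cc(OCc2ccccc2)c(Cc2c(OCc3ccccc3)c(C)c(OC)c3c2O[C@H](c2ccccc2)CC3O)c2c1C(O)C[C@@H](c1ccccc1)O2 | intermediate
23 | (2S)-7-(benzyloxy)-8-{[(2S)-7-(benzyloxy)-5-methoxy-2-phenylchroman-8-yl]methyl}-5-methoxy-6-methyl-2-phenylchromane | COc1cc(OCc2ccccc2)c(Cc2c(OCc3ccccc3)c(C)c(OC)c3c2O[C@H](c2ccccc2)CC3)c2c1CC[C@@H](c1ccccc1)O2 | intermediate
24 | (2S)-8-{[(2S)-7-hydroxy-5-methoxy-2-phenylchroman-8-yl]methyl}-5-methoxy-6-methyl-2-phenylchroman-7-ol | COc1cc(O)c(Cc2c(O)c(C)c(OC)c3c2O[C@H](c2ccccc2)CC3)c2c1CC[C@@H](c1ccccc1)O2 | target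

## Step count and least certain steps

Total: 13 steps. Longest linear sequence: 12 steps (steps 1 to 4 and 6 to 13, from 2,4,6-trihydroxybenzaldehyde 1); the ring A branch contributes step 5.

**Step 9 (key step).** The double annulation may stall or leak at one site. Possible leaks are alkyne coupling without carbon monoxide insertion (followed by closure to a benzofuran), capture of the aroylpalladium species by the amine, 5-exo closure, or slow oxidative addition into an electron-rich, doubly ortho-substituted C–I bond that carries phenoxides. Because two sites must both succeed, any per-site leakage counts twice. Fallback, setting out from tetraphenol 13: Friedel–Crafts acetylation (Ac2O, BF3·OEt2) at the two free ring carbons gives the bis(2-hydroxyacetophenone) F1. Claisen–Schmidt condensation with benzaldehyde (KOH, EtOH) gives the bis(2'-hydroxychalcone) F2. Oxidative cyclisation with catalytic I2 in DMSO at 130 °C returns to the route at bis-flavone 19.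

**Step 7.** In acid the free bis-phloroglucinol methane can undergo ipso protonation and cleavage at the bridge, which the silane would make irreversible. Methoxymethyl cations may also alkylate the free ring carbons before they are reduced. Fallback, setting out from carbinol 12: hydrogenolysis of the benzhydrylic hydroxyl (H2, Pd/C, EtOAc) gives the tetrakis(MOM) diarylmethane F3. Methanolysis of the acetals (HCl, MeOH, rt), in which methanol traps the formaldehyde unit, returns to the route at 13.

**Step 8.** Over-iodination of ring A at its second equivalent carbon, oxidation of the polyphenol by iodine, and ipso attack at the bridge carbon with loss of one aryl group are all possible. Fallback, setting out from 12 by way of the tetrakis(MOM) diarylmethane F3 (made as in the fallback to step 7): iodination of the less activated ether with N-iodosuccinimide (2 equiv, MeCN) gives the bis-iodo tetrakis(MOM) ether F4. Removal of the acetals (HCl, MeOH) returns to the route at 14.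

**Step 11.** Facial selectivity may be poor, or the hydrogenation may stall at one unit, because the C8 substituent (the other flavone) crowds the pyranone. The base in the catalyst mixture may also open the flavanone to a chalcone and erode C2. Fallback, setting out from bis-iodide 14:
- the carbonylative annulation of step 9 is run with ethynyltrimethylsilane in place of 15; the bis(silyl ynone) F5 loses silicon under the amine conditions and closes to the bis-chromone F6;
- benzylation (BnBr, K2CO3) gives the bis-chromone dibenzyl ether F7;
- asymmetric conjugate addition of PhB(OH)2, catalysed by Pd(OCOCF3)2 and the appropriate enantiomer of the tert-butyl pyridine-oxazoline ligand, forms the C2–phenyl bonds.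

This returns to the route at bis-flavanone 21, which enters the NaBH4 stage of step 11.

**Step 12.** The C4 cation may be captured by an electron-rich ring of a second molecule (the Friedel–Crafts process by which flavan-4-ols oligomerise) or lose a proton to give a flavene. The benzyl ethers may also be partly lost by acidolysis. Fallback, setting out from 22: a Barton–McCombie deoxygenation. NaH, CS2 and MeI give the bis(S-methyl xanthate) F8, and Bu3SnH with AIBN in toluene at 110 °C returns to the route at 23 by a radical path with no cation at C4.

## Further compounds

F1 | step 9 | 13 carrying an acetyl group on each formerly free ring carbon, bis(2-hydroxyacetophenone) | COc1cc(O)c(Cc2c(O)c(C)c(OC)c(C(C)=O)c2O)c(O)c1C(C)=O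
F2 | step 9 | bis(2'-hydroxychalcone), both alkenes E | COc1cc(O)c(Cc2c(O)c(C)c(OC)c(C(=O)/C=C/c3ccccc3)c2O)c(O)c1C(=O)/C=C/c1ccccc1
F3 | step 7 | 1-methoxy-4-{[4-methoxy-2,6-bis(methoxymethoxy)phenyl]methyl}-3,5-bis(methoxymethoxy)-2-methylbenzene, tetrakis(MOM) diarylmethane | COCOc1cc(OC)cc(OCOC)c1Cc1c(OCOC)cc(OC)c(C)c1OCOC
F4 | step 8 | bis-iodo tetrakis(MOM) diarylmethane, tetrakis(MOM) ether of 14 | COCOc1cc(OC)c(I)c(OCOC)c1Cc1c(OCOC)c(I)c(OC)c(C)c1OCOC
F5 | step 11 | bis(silyl ynone): 14 with each iodine replaced by a 3-(trimethylsilyl)prop-2-ynoyl group (not isolated) | COc1cc(O)c(Cc2c(O)c(C)c(OC)c(C(=O)C#C[Si](C)(C)C)c2O)c(O)c1C(=O)C#C[Si](C)(C)C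
F6 | step 11 | 7-hydroxy-8-[(7-hydroxy-5-methoxy-6-methyl-4-oxo-4H-chromen-8-yl)methyl]-5-methoxy-4H-chromen-4-one, bis-chromone | COc1cc(O)c(Cc2c(O)c(C)c(OC)c3c2OC=CC3=O)c2c1C(=O)C=CO2
F7 | step 11 | 7,7'-dibenzyl ether of the bis-chromone | COc1cc(OCc2ccccc2)c(Cc2c(OCc3ccccc3)c(C)c(OC)c3c2OC=CC3=O)c2c1C(=O)C=CO2
F8 | step 12 | bis(S-methyl xanthate) of 22, both C2 centres S, C4 epimers | COc1cc(OCc2ccccc2)c(Cc2c(OCc3ccccc3)c(C)c(OC)c3c2O[C@H](c2ccccc2)CC3OC(=S)SC)c2c1C(OC(=S)SC)C[C@@H](c1ccccc1)O2
A1 | alternative 1 | bis-MOM diarylcarbinol of the target skeleton, both C2 centres S, carbinol carbon as epimers | COc1cc(OCOC)c(C(O)c2c(OCOC)c(C)c(OC)c3c2O[C@H](c2ccccc2)CC3)c2c1CC[C@@H](c1ccccc1)O2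
A2 | alternative 1 | (1S)-3-[2-bromo-6-methoxy-4-(methoxymethoxy)-5-methylphenyl]-1-phenylpropan-1-ol | COCOc1cc(Br)c(CC[C@H](O)c2ccccc2)c(OC)c1C
A3 | alternative 1 | (2S)-5-methoxy-7-(methoxymethoxy)-2-phenylchromane-8-carbaldehyde | COc1cc(OCOC)c(C=O)c2c1CC[C@@H](c1ccccc1)O2
A4 | alternative 2 | bis[(S)-1-phenylprop-2-ynyl] ether of the 7,7'-dibenzylated tetraphenol | COc1cc(OCc2ccccc2)c(Cc2c(OCc3ccccc3)c(C)c(OC)cc2O[C@H](c2ccccc2)C#C)c(O[C@@H](C#C)c2ccccc2)c1
A5 | alternative 2 | 8,8'-methylene-bridged bis[(2S)-7-benzyloxy-5-methoxy-2-phenyl-2H-chromene], one ring 6-methyl | COc1cc(OCc2ccccc2)c(Cc2c(OCc3ccccc3)c(C)c(OC)c3c2O[C@H](c2ccccc2)C=C3)c2c1C=C[C@@H](c1ccccc1)O2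
A6 | alternative 3 | methylene-bridged bis(2-vinylphenol), C7 oxygens benzylated | COc1cc(OCc2ccccc2)c(Cc2c(OCc3ccccc3)c(C)c(OC)c(C=C)c2O)c(O)c1C=C
A7 | alternative 3 | (E)-cinnamyl methyl carbonate | COC(=O)OC/C=C/c1ccccc1
A8 | alternative 3 | bis[(S)-1-phenylallyl] aryl ether of the bridged bis(2-vinylphenol) | COc1cc(OCc2ccccc2)c(Cc2c(OCc3ccccc3)c(C)c(OC)c(C=C)c2O[C@H](c2ccccc2)C=C)c(O[C@@H](C=C)c2ccccc2)c1C=C
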